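**Retrosynthetic overview**
1. Target 12 ⇒ N-H bis-epoxide 10 + palmitic acid 9: the indole C3–CH bond and the CH2–O ester bond come from one stereoinvertive 1,2-indolyl shift of an (R)-epoxyprenyl group at C3.
2. 10 ⇒ N-Boc bis-epoxide 8 ⇒ prenyl compound 7, by Shi epoxidation with the ent-ketone ((S)-oxirane on the C5 chain).
3. 7 ⇒ aryl bromide 5 + prenylstannane 6 (Stille); 5 ⇒ alkene 4, by Shi epoxidation with the D-fructose ketone ((R)-oxirane on the C3 chain, first stereocentre).
4. 4 ⇒ 5-bromoindole 1 + prenyl bromide 2 (C3 prenylation, then N-Boc).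
5. Ring order: indole bought; oxirane on the C3 chain; oxirane on the C5 chain; a short-lived cyclopropane in the last step, opened again.

Assumption: the SMILES is read as (S) at the indolyl-bearing carbon and (S) at the oxirane carbon, and both enantiomers of the Shi ketone count as purchasable catalysts.

**Step 1**
Reactants: 1 5-bromo-1H-indole; 2 1-bromo-3-methylbut-2-ene (prenyl bromide)
Product: 3 5-bromo-3-(3-methylbut-2-en-1-yl)-1H-indole
Conditions: Zn(OTf)2 (0.6 equiv), Bu4NI (0.5 equiv), i-Pr2NEt (1.1 equiv), PhMe, rt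
Reagents that add atoms: 1-bromo-3-methylbut-2-ene (compound 2), CC(C)=CCBr
Why: The zinc indolide is alkylated at C3 by the prenyl iodide formed in situ (Friedel–Crafts-type C3 allylation of an N-metalated indole), SN2 at the primary allylic carbon giving the linear prenyl group; no stereocentre.

**Step 2**
Reactants: 3 5-bromo-3-(3-methylbut-2-en-1-yl)-1H-indole
Product: 4 tert-butyl 5-bromo-3-(3-methylbut-2-en-1-yl)-1H-indole-1-carboxylate
Conditions: Boc2O (1.2 equiv), DMAP (5 mol %), MeCN, rt
Reagents that add atoms: di-tert-butyl dicarbonate (Boc2O), CC(C)(C)OC(=O)OC(=O)OC(C)(C)C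
Why: DMAP-catalysed N-acylation gives the carbamate, which deactivates the C2=C3 bond so that dioxiranes later attack only the side-chain alkenes and which catalytic methoxide removes at the end.

**Step 3**
Reactants: 4 tert-butyl 5-bromo-3-(3-methylbut-2-en-1-yl)-1H-indole-1-carboxylate
Product: 5 tert-butyl 5-bromo-3-{[(2R)-3,3-dimethyloxiran-2-yl]methyl}-1H-indole-1-carboxylate
Conditions: D-fructose-derived Shi ketone (30 mol %), Oxone (2KHSO5·KHSO4·K2SO4), K2CO3, Bu4NHSO4 (cat.), MeCN–CH2(OMe)2–aq. Na2B4O7 buffer (pH about 10.5), 0 °C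
Reagents that add atoms: potassium peroxymonosulfate (KHSO5, from Oxone), [K+].[O-]S(=O)(=O)OO
Why: Shi asymmetric epoxidation, in which the chiral dioxirane transfers oxygen through a spiro transition state to one face of the trisubstituted alkene; the D-fructose ketone gives the (R)-oxirane (same facial sense as its (R,R) epoxides from trans alkenes), expected near 90% ee, and the carbamate-deactivated indole is untouched.

**Step 4**
Reactants: 5 tert-butyl 5-bromo-3-{[(2R)-3,3-dimethyloxiran-2-yl]methyl}-1H-indole-1-carboxylate; 6 tributyl(3-methylbut-2-en-1-yl)stannane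
Product: 7 tert-butyl 3-{[(2R)-3,3-dimethyloxiran-2-yl]methyl}-5-(3-methylbut-2-en-1-yl)-1H-indole-1-carboxylate
Conditions: 6 (1.5 equiv), Pd(PPh3)4 (5 mol %), DMF, 90 °C
Reagents that add atoms: tributyl(3-methylbut-2-en-1-yl)stannane (compound 6), CCCC[Sn](CCCC)(CCCC)CC=C(C)C
Why: Stille coupling, in which oxidative addition of the aryl bromide to zerovalent palladium, allyl transfer from tin and reductive elimination at the unsubstituted allyl terminus give the linear prenyl arene under neutral conditions that spare oxirane and carbamate; no new stereocentre.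

**Step 5**
Reactants: 7 tert-butyl 3-{[(2R)-3,3-dimethyloxiran-2-yl]methyl}-5-(3-methylbut-2-en-1-yl)-1H-indole-1-carboxylate
Product: 8 tert-butyl 3-{[(2R)-3,3-dimethyloxiran-2-yl]methyl}-5-{[(2S)-3,3-dimethyloxiran-2-yl]methyl}-1H-indole-1-carboxylate
Conditions: ent-Shi ketone (L-fructose-derived, 30 mol %), Oxone (2KHSO5·KHSO4·K2SO4), K2CO3, Bu4NHSO4 (cat.), MeCN–CH2(OMe)2–aq. Na2B4O7 buffer (pH about 10.5), 0 °C
Reagents that add atoms: potassium peroxymonosulfate (KHSO5, from Oxone), [K+].[O-]S(=O)(=O)OO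
Why: Shi epoxidation with the enantiomeric ketone gives the (S)-oxirane under catalyst control (the remote (R)-oxirane has no influence), and because the minor enantiomers of both epoxidations end up in a diastereomer, the (R,S) isomer is of very high ee (expected dr about 9:1).

**Step 6**
Reactants: 8 tert-butyl 3-{[(2R)-3,3-dimethyloxiran-2-yl]methyl}-5-{[(2S)-3,3-dimethyloxiran-2-yl]methyl}-1H-indole-1-carboxylate; 9 hexadecanoic acid (palmitic acid)
Product: 12 (2S)-2-(5-{[(2S)-3,3-dimethyloxiran-2-yl]methyl}-1H-indol-3-yl)-3-hydroxy-3-methylbutyl hexadecanoate, via N-H bis-epoxide 10 (not isolated), via spirocyclopropane indolenine 11 (not isolated)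
Conditions: NaOMe (0.2 equiv), MeOH–THF, 0 °C to rt; then 9 (5 equiv), evaporate, PhMe (0.05 M), 50 °C
Reagents that add atoms: hexadecanoic acid (compound 9), CCCCCCCCCCCCCCCC(=O)O
Why: Proposed new method: after routine methoxide-catalysed loss of the Boc group, the free indole C3 attacks the acid-hydrogen-bonded C3-chain oxirane at its secondary carbon in a 3-exo-tet manner with inversion (the tertiary carbon cannot be reached through a three-membered transition state and the weak acid in toluene does not ionise it), giving the N-protonated spirocyclopropane 11 as its palmitate ion pair, whose unhindered CH2 is opened by palmitate with rearomatisation, so that the (R)-oxirane carbon becomes the (S)-configured indolyl-bearing carbon of 12 while the C5 oxirane, having no neighbouring nucleophile, stays intact; the closest known reaction type is Ar1-3 (phenonium-like) participation in the solvolysis of 2-(indol-3-yl)ethyl sulfonates via spirocyclopropane indolenines, together with the aryl-shifted opening of electron-rich benzyl oxiranes.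

**Compound list**
1 | 5-bromo-1H-indole | Brc1ccc2[nH]ccc2c1 | starting material
2 | 1-bromo-3-methylbut-2-ene | CC(C)=CCBr | starting material
3 | 5-bromo-3-(3-methylbut-2-en-1-yl)-1H-indole | CC(C)=CCc1c[nH]c2ccc(Br)cc12 | intermediate
4 | tert-butyl 5-bromo-3-(3-methylbut-2-en-1-yl)-1H-indole-1-carboxylate | CC(C)=CCc1cn(C(=O)OC(C)(C)C)c2ccc(Br)cc12 | intermediate
5 | tert-butyl 5-bromo-3-{[(2R)-3,3-dimethyloxiran-2-yl]methyl}-1H-indole-1-carboxylate | CC(C)(C)OC(=O)n1cc(C[C@H]2OC2(C)C)c2cc(Br)ccc12 | intermediate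
6 | tributyl(3-methylbut-2-en-1-yl)stannane | CCCC[Sn](CCCC)(CCCC)CC=C(C)C | starting material
7 | tert-butyl 3-{[(2R)-3,3-dimethyloxiran-2-yl]methyl}-5-(3-methylbut-2-en-1-yl)-1H-indole-1-carboxylate | CC(C)(C)OC(=O)n1cc(C[C@H]2OC2(C)C)c2cc(CC=C(C)C)ccc12 | intermediate
8 | tert-butyl 3-{[(2R)-3,3-dimethyloxiran-2-yl]methyl}-5-{[(2S)-3,3-dimethyloxiran-2-yl]methyl}-1H-indole-1-carboxylate | CC(C)(C)OC(=O)n1cc(C[C@H]2OC2(C)C)c2cc(C[C@@H]3OC3(C)C)ccc12 | intermediate
9 | hexadecanoic acid (palmitic acid) | CCCCCCCCCCCCCCCC(=O)O | starting material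
10 | 3-{[(2R)-3,3-dimethyloxiran-2-yl]methyl}-5-{[(2S)-3,3-dimethyloxiran-2-yl]methyl}-1H-indole | [nH]1cc(C[C@H]2OC2(C)C)c2cc(C[C@@H]3OC3(C)C)ccc12 | intermediate
11 | 2-[(2R)-5'-{[(2S)-3,3-dimethyloxiran-2-yl]methyl}spiro[cyclopropane-1,3'-indol]-2-yl]propan-2-ol (spiro centre either way; present as its N-protonated palmitate ion pair) | CC(C)(O)[C@@H]1CC12C=Nc3ccc(C[C@@H]4OC4(C)C)cc23 | intermediate
12 | (2S)-2-(5-{[(2S)-3,3-dimethyloxiran-2-yl]methyl}-1H-indol-3-yl)-3-hydroxy-3-methylbutyl hexadecanoate | CCCCCCCCCCCCCCCC(=O)OC[C@H](c1c[nH]c2ccc(C[C@@H]3OC3(C)C)cc12)C(C)(C)O | target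

**Total step count:** 6. **Longest linear sequence:** 6 steps (from 1).

**Steps most likely to fail**

Step 6 (the proposed new step). The risks are opening of the C3-chain oxirane at its tertiary carbon or hydride shift to a ketone, attack of palmitate on the cyclopropane CH instead of CH2 (unrearranged secondary ester), and slow acidolysis of the C5 oxirane. The fallback uses known chemistry only, sets out from 1 and comes back at 12; it builds the branched side chain by an ester aldol and sets its configuration by enzymatic resolution. Compound 1 is alkylated at C3 with ethyl diazoacetate under Cu(OTf)2 catalysis to give ethyl 2-(5-bromo-1H-indol-3-yl)acetate F1. Boc2O/DMAP gives tert-butyl 5-bromo-3-(2-ethoxy-2-oxoethyl)-1H-indole-1-carboxylate F2. Stille coupling with 6 (Pd(PPh3)4, DMF) gives tert-butyl 3-(2-ethoxy-2-oxoethyl)-5-(3-methylbut-2-en-1-yl)-1H-indole-1-carboxylate F3. Shi epoxidation with the ent-ketone gives tert-butyl 5-{[(2S)-3,3-dimethyloxiran-2-yl]methyl}-3-(2-ethoxy-2-oxoethyl)-1H-indole-1-carboxylate F4. LiN(i-Pr)2 in THF at −78 °C followed by acetone gives the aldol tert-butyl 5-{[(2S)-3,3-dimethyloxiran-2-yl]methyl}-3-(1-ethoxy-3-hydroxy-3-methyl-1-oxobutan-2-yl)-1H-indole-1-carboxylate F5 as both epimers at the new centre. LiBH4 reduces the ester to tert-butyl 3-(1,3-dihydroxy-3-methylbutan-2-yl)-5-{[(2S)-3,3-dimethyloxiran-2-yl]methyl}-1H-indole-1-carboxylate F6, and catalytic NaOMe in MeOH removes the carbamate to give 2-(5-{[(2S)-3,3-dimethyloxiran-2-yl]methyl}-1H-indol-3-yl)-3-methylbutane-1,3-diol F7. A lipase (immobilised Candida antarctica lipase B or Burkholderia cepacia lipase) with vinyl palmitate in t-BuOMe then acylates the primary hydroxyl of one epimer only (kinetic resolution, at most 50%). If the enzyme prefers the (2S) epimer this gives 12 directly; if it prefers the (2R) epimer, the untouched (2S)-diol is recovered and acylated with palmitoyl chloride/pyridine at 0 °C to 12.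

Step 4 (Stille prenylation). The risks are partial transfer through the substituted allyl terminus (reverse-prenyl isomer) and attack of tributyltin bromide on the oxirane at 90 °C. The fallback sets out from 5 and comes back at 7; it installs an allyl group first, which has no regiochemical ambiguity, and makes the trisubstituted alkene afterwards. Stille coupling of 5 with allyltributylstannane (Pd(PPh3)4, DMF) gives tert-butyl 3-{[(2R)-3,3-dimethyloxiran-2-yl]methyl}-5-(prop-2-en-1-yl)-1H-indole-1-carboxylate F8. Cross-metathesis with excess 2-methylbut-2-ene and the second-generation Grubbs catalyst at 40 °C then gives 7.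

Step 1 (C3 prenylation). The risks are N- and C2-alkylation, double alkylation and a modest yield with the electron-poor bromoindole. The fallback sets out from 1 and comes back at 4; it replaces the Friedel–Crafts alkylation by a halogen-selective cross-coupling. Iodination (I2, KOH, DMF) gives 5-bromo-3-iodo-1H-indole F9. Boc2O/DMAP gives tert-butyl 5-bromo-3-iodo-1H-indole-1-carboxylate F10. Stille coupling with 6 (Pd2(dba)3, AsPh3, DMF, 40 °C) takes place at the C–I bond only and gives 4.

**Further compounds**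
F1 | step 6 | ethyl 2-(5-bromo-1H-indol-3-yl)acetate | CCOC(=O)Cc1c[nH]c2ccc(Br)cc12
F2 | step 6 | tert-butyl 5-bromo-3-(2-ethoxy-2-oxoethyl)-1H-indole-1-carboxylate | CCOC(=O)Cc1cn(C(=O)OC(C)(C)C)c2ccc(Br)cc12
F3 | step 6 | tert-butyl 3-(2-ethoxy-2-oxoethyl)-5-(3-methylbut-2-en-1-yl)-1H-indole-1-carboxylate | CCOC(=O)Cc1cn(C(=O)OC(C)(C)C)c2ccc(CC=C(C)C)cc12
F4 | step 6 | tert-butyl 5-{[(2S)-3,3-dimethyloxiran-2-yl]methyl}-3-(2-ethoxy-2-oxoethyl)-1H-indole-1-carboxylate | CCOC(=O)Cc1cn(C(=O)OC(C)(C)C)c2ccc(C[C@@H]3OC3(C)C)cc12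
F5 | step 6 | tert-butyl 5-{[(2S)-3,3-dimethyloxiran-2-yl]methyl}-3-(1-ethoxy-3-hydroxy-3-methyl-1-oxobutan-2-yl)-1H-indole-1-carboxylate (both epimers at the ester alpha carbon) | CCOC(=O)C(c1cn(C(=O)OC(C)(C)C)c2ccc(C[C@@H]3OC3(C)C)cc12)C(C)(C)O
F6 | step 6 | tert-butyl 3-(1,3-dihydroxy-3-methylbutan-2-yl)-5-{[(2S)-3,3-dimethyloxiran-2-yl]methyl}-1H-indole-1-carboxylate (both epimers at C2 of the diol) | OCC(c1cn(C(=O)OC(C)(C)C)c2ccc(C[C@@H]3OC3(C)C)cc12)C(C)(C)O
F7 | step 6 | 2-(5-{[(2S)-3,3-dimethyloxiran-2-yl]methyl}-1H-indol-3-yl)-3-methylbutane-1,3-diol (both epimers at C2) | OCC(c1c[nH]c2ccc(C[C@@H]3OC3(C)C)cc12)C(C)(C)O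
F8 | step 4 | tert-butyl 3-{[(2R)-3,3-dimethyloxiran-2-yl]methyl}-5-(prop-2-en-1-yl)-1H-indole-1-carboxylate | CC(C)(C)OC(=O)n1cc(C[C@H]2OC2(C)C)c2cc(CC=C)ccc12
F9 | step 1 | 5-bromo-3-iodo-1H-indole | Brc1ccc2[nH]cc(I)c2c1
F10 | step 1 | tert-butyl 5-bromo-3-iodo-1H-indole-1-carboxylate | CC(C)(C)OC(=O)n1cc(I)c2cc(Br)ccc12
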